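**Plan**
Cuts, in retrosynthetic order: the two phenolic O–benzyl bonds (protection only), ring bond O1–C2, both benzylic C–O bonds (back to C–B), the C2–aryl and C5–aryl bonds together, and last C3–C4.
Enabling feature: in the single ring (O1, C2, C3, C4, C5), C3 and C4 are both S and carry methyl groups. C2 and C5 carry the same aryl group and differ only in sense (C2 S, C5 R). The ring therefore unfolds to a chain with a twofold axis through C3–C4, and inverting either homotopic benzylic carbon gives the target.
Forward order: C3–C4 by enolate dimerisation, both aryl–carbon bonds in one two-directional lithiation–borylation, then the only ring by 5-exo-tet closure of O1–C2.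
Stereochemistry: C3 and C4 come from an oxazolidinone auxiliary. Both benzylic centres come from (−)-sparteine plus stereospecific boron chemistry. C2 is then inverted in the ring closure, while the C5–O bond is never broken.

Key step: step 6

Remarks: Ar = 4-(benzyloxy)-3,5-dimethoxyphenyl and pin = pinacolato. In the boronates the methyl-bearing carbons next to a C–B carbon take the descriptor R only because boron ranks below carbon; no bond at these centres changes. Assumption: (−)-sparteine free base is taken as purchasable and is recovered by acid extraction.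

Step 1
Reactants: 1 (4R)-4-benzyl-3-propanoyl-1,3-oxazolidin-2-one (two molecules)
Product: 3 (2S,3S)-1,4-bis[(4R)-4-benzyl-2-oxo-1,3-oxazolidin-3-yl]-2,3-dimethylbutane-1,4-dione, via lithium Z-enolate 2 (not isolated)
Conditions: LDA (1.05 equiv), THF, −78 °C; anhydrous CuCl2 (1.1 equiv), THF–DMF, −78 → 0 °C
Reagents that add atoms: lithium diisopropylamide, CC(C)N([Li])C(C)C (lithium of 2 only)
Why: Copper(II)-mediated oxidative enolate homocoupling should join two chelated Z-enolates through the faces turned away from the auxiliary benzyl groups, so the C3–C4 bond and both methyl-bearing centres arise as S,S under auxiliary control and any meso isomer is a separable diastereomer.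

Step 2
Reactants: 3 (2S,3S)-bis-imide
Product: 4 (2S,3S)-2,3-dimethylbutane-1,4-diol
Conditions: LiBH4 (4 equiv), MeOH (4 equiv), THF, 0 °C → rt
Reagents that add atoms: none
Why: Reductive cleavage of N-acyloxazolidinones with lithium borohydride attacks only the exocyclic carbonyl groups and takes both to primary alcohols under conditions too mild to enolise the α-centres, and the auxiliary is recovered.

Step 3
Reactants: 4 (2S,3S)-2,3-dimethylbutane-1,4-diol; 5 N,N-diisopropylcarbamoyl chloride
Product: 6 (2S,3S)-2,3-dimethylbutane-1,4-diyl bis(N,N-diisopropylcarbamate)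
Conditions: 5 (2.5 equiv), Et3N (3 equiv), DMAP (cat), CH2Cl2, reflux
Reagents that add atoms: 5 N,N-diisopropylcarbamoyl chloride, CC(C)N(C(C)C)C(=O)Cl
Why: O-Carbamoylation of primary alcohols by nucleophilic acyl substitution is the standard entry to lithiation-directing carbamates and touches no stereocentre.

Step 4
Reactants: 7 4-bromo-2,6-dimethoxyphenol
Product: 8 2-(benzyloxy)-5-bromo-1,3-dimethoxybenzene
Conditions: BnBr, K2CO3, DMF, 50 °C
Reagents that add atoms: benzyl bromide, BrCc1ccccc1
Why: Williamson ether synthesis on the phenoxide installs a group that should survive boronate chemistry, alkaline peroxide and MsCl/Et3N and can be removed later without acid or base.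

Step 5
Reactants: 8 2-(benzyloxy)-5-bromo-1,3-dimethoxybenzene; 9 bis(pinacolato)diboron
Product: 10 2-[4-(benzyloxy)-3,5-dimethoxyphenyl]-4,4,5,5-tetramethyl-1,3,2-dioxaborolane
Conditions: PdCl2(dppf) (3 mol %), KOAc (3 equiv), 1,4-dioxane, 90 °C
Reagents that add atoms: 9 bis(pinacolato)diboron, CC1(C)OB(OC1(C)C)B1OC(C)(C)C(C)(C)O1
Why: Miyaura borylation of an unhindered aryl bromide (both ortho positions are C–H) proceeds through oxidative addition, acetate-assisted transmetallation and reductive elimination, and tolerates the ether groups.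

Step 6
Reactants: 6 (2S,3S)-2,3-dimethylbutane-1,4-diyl bis(N,N-diisopropylcarbamate); 10 aryl pinacol boronate (two molecules incorporated)
Product: 13 (1R,2R,3R,4R)-1,4-bis[4-(benzyloxy)-3,5-dimethoxyphenyl]-2,3-dimethylbutane-1,4-diyl bis(pinacol boronate), via dilithio bis-carbamate 11 (not isolated), via bis-boronate complex 12 (not isolated)
Conditions: s-BuLi (2.6 equiv), (−)-sparteine (2.6 equiv), Et2O, −78 °C, 6 h; 10 (3.0 equiv), −78 °C, 2 h; MgBr2·OEt2 (3 equiv), −78 °C → reflux, 16 h
Reagents that add atoms: s-butyllithium, CCC(C)[Li] (lithium of 11 and 12 only)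
Why: s-BuLi bound to (−)-sparteine is held by each carbamate carbonyl and removes the pro-S hydrogen of the adjacent OCH2 group, so the configurationally stable (1S,4S)-dilithio compound 11 is fully formed at −78 °C before any arene is in the flask. Each carbanion then adds to the boron of 10 with retention to give 12, and on warming with MgBr2 the electron-rich aryl group shifts from boron to carbon antiperiplanar to the leaving carbamate, hence with inversion, which makes the C2–aryl and C5–aryl bonds. The closest known reaction is the sparteine-mediated lithiation–borylation of primary alkyl carbamates with aryl pinacol boronates (asymmetric deprotonation followed by a Matteson-type 1,2-metallate rearrangement), used here at two remote sites of one molecule in the same operation. No ring is closed in this step. Both new benzylic stereocentres come out R because the diamine chooses the proton and the retention–inversion sequence at boron is stereospecific, so the adjacent methyl groups have no say. The step needs the same sense of deprotonation and full conversion at both ends, which the twofold axis of 6 secures by making the two OCH2 groups homotopic (one substrate–reagent pairing, met twice), while the four-carbon spacing and the bulky diisopropylcarbamoyl groups keep one lithiated end from attacking the other, and an end set wrongly would give an unsymmetrical diastereomer removable by chromatography.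

Step 7
Reactants: 13 C2-symmetric bis(pinacol boronate)
Product: 14 (1R,2S,3S,4R)-1,4-bis[4-(benzyloxy)-3,5-dimethoxyphenyl]-2,3-dimethylbutane-1,4-diol
Conditions: 30% aq H2O2, 2 M NaOH, THF, 0 °C → rt
Reagents that add atoms: hydrogen peroxide, OO
Why: Alkaline peroxide oxidation of boronic esters proceeds by addition of hydroperoxide to boron and carbon-to-oxygen 1,2-migration with retention, so both benzylic centres stay R and the benzyl and methyl ethers are inert.

Step 8
Reactants: 14 (1R,2S,3S,4R)-diol
Product: 16 (2S,3S,4S,5R)-2,5-bis[4-(benzyloxy)-3,5-dimethoxyphenyl]-3,4-dimethyloxolane, via monomesylate 15 (not isolated)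
Conditions: MsCl (1.05 equiv), Et3N (4 equiv), CH2Cl2, −20 °C → rt
Reagents that add atoms: methanesulfonyl chloride, CS(=O)(=O)Cl (atoms held only in 15)
Why: Sulfonate activation followed by an intramolecular Williamson-type 5-exo-tet displacement should let the remaining hydroxyl expel the mesylate formed at either homotopic end faster than a second mesylation, with inversion (R to S at C2, aryl now trans to the C3 methyl), while a partly ionised pathway would close to the same trans arrangement and C5 stays R because its C–O bond is never broken.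

Step 9
Reactants: 16 dibenzyl ether of the target
Product: 17 4,4'-[(2S,3S,4S,5R)-3,4-dimethyloxolane-2,5-diyl]bis(2,6-dimethoxyphenol)
Conditions: H2 (1 atm), 10% Pd/C, EtOAc, rt, stopped at full debenzylation
Reagents that add atoms: none
Why: Catalytic hydrogenolysis cleaves aryl benzyl ethers much faster than the hindered secondary ring C–O bonds, a selectivity well established for benzyl-protected 2,5-diaryloxolane lignans, and the neutral medium avoids the acid that would epimerise C5.

**Compound list**
1 | (4R)-4-benzyl-3-propanoyl-1,3-oxazolidin-2-one | CCC(=O)N1[C@H](Cc2ccccc2)COC1=O | starting material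
2 | lithium (Z)-enolate of 1 | C/C=C(\O[Li])N1[C@H](Cc2ccccc2)COC1=O | intermediate
3 | (2S,3S)-1,4-bis[(4R)-4-benzyl-2-oxo-1,3-oxazolidin-3-yl]-2,3-dimethylbutane-1,4-dione | O=C([C@@H](C)[C@H](C)C(=O)N1[C@H](Cc2ccccc2)COC1=O)N1[C@H](Cc2ccccc2)COC1=O | intermediate
4 | (2S,3S)-2,3-dimethylbutane-1,4-diol | OC[C@@H](C)[C@H](C)CO | intermediate
5 | N,N-diisopropylcarbamoyl chloride | CC(C)N(C(C)C)C(=O)Cl | starting material
6 | (2S,3S)-2,3-dimethylbutane-1,4-diyl bis(N,N-diisopropylcarbamate) | CC(C)N(C(C)C)C(=O)OC[C@@H](C)[C@H](C)COC(=O)N(C(C)C)C(C)C | intermediate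
7 | 4-bromo-2,6-dimethoxyphenol | COc1cc(Br)cc(OC)c1O | starting material
8 | 2-(benzyloxy)-5-bromo-1,3-dimethoxybenzene | COc1cc(Br)cc(OC)c1OCc1ccccc1 | intermediate
9 | bis(pinacolato)diboron | CC1(C)OB(OC1(C)C)B1OC(C)(C)C(C)(C)O1 | starting material
10 | 2-[4-(benzyloxy)-3,5-dimethoxyphenyl]-4,4,5,5-tetramethyl-1,3,2-dioxaborolane | COc1cc(B2OC(C)(C)C(C)(C)O2)cc(OC)c1OCc1ccccc1 | intermediate
11 | (1S,2S,3S,4S)-1,4-dilithio-2,3-dimethylbutane-1,4-diyl bis(N,N-diisopropylcarbamate), each lithium bound to (−)-sparteine (ligand not drawn) | CC(C)N(C(C)C)C(=O)O[C@@H]([Li])[C@@H](C)[C@H](C)[C@H]([Li])OC(=O)N(C(C)C)C(C)C | intermediate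
12 | dilithium (1S,2S,3S,4S)-bis-boronate complex, each carbinol carbon bearing OC(O)N(i-Pr)2 and B(Ar)(pin) | [Li+].[Li+].CC(C)N(C(C)C)C(=O)O[C@@H]([B-]1(c2cc(OC)c(OCc3ccccc3)c(OC)c2)OC(C)(C)C(C)(C)O1)[C@@H](C)[C@H](C)[C@H]([B-]1(c2cc(OC)c(OCc3ccccc3)c(OC)c2)OC(C)(C)C(C)(C)O1)OC(=O)N(C(C)C)C(C)C | intermediate
13 | (1R,2R,3R,4R)-1,4-bis[4-(benzyloxy)-3,5-dimethoxyphenyl]-2,3-dimethylbutane-1,4-diyl bis(pinacol boronate) | CC1(C)OB(OC1(C)C)[C@@H](c1cc(OC)c(OCc2ccccc2)c(OC)c1)[C@@H](C)[C@H](C)[C@@H](B1OC(C)(C)C(C)(C)O1)c1cc(OC)c(OCc2ccccc2)c(OC)c1 | intermediate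
14 | (1R,2S,3S,4R)-1,4-bis[4-(benzyloxy)-3,5-dimethoxyphenyl]-2,3-dimethylbutane-1,4-diol | O[C@@H](c1cc(OC)c(OCc2ccccc2)c(OC)c1)[C@@H](C)[C@H](C)[C@@H](O)c1cc(OC)c(OCc2ccccc2)c(OC)c1 | intermediate
15 | (1R,2S,3S,4R)-1,4-bis[4-(benzyloxy)-3,5-dimethoxyphenyl]-4-hydroxy-2,3-dimethylbutyl methanesulfonate | CS(=O)(=O)O[C@@H](c1cc(OC)c(OCc2ccccc2)c(OC)c1)[C@@H](C)[C@H](C)[C@@H](O)c1cc(OC)c(OCc2ccccc2)c(OC)c1 | intermediate
16 | (2S,3S,4S,5R)-2,5-bis[4-(benzyloxy)-3,5-dimethoxyphenyl]-3,4-dimethyloxolane | COc1cc([C@H]2O[C@@H](c3cc(OC)c(OCc4ccccc4)c(OC)c3)[C@@H](C)[C@@H]2C)cc(OC)c1OCc1ccccc1 | intermediate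
17 | 4,4'-[(2S,3S,4S,5R)-3,4-dimethyloxolane-2,5-diyl]bis(2,6-dimethoxyphenol) | COc1cc([C@H]2O[C@@H](c3cc(OC)c(O)c(OC)c3)[C@@H](C)[C@@H]2C)cc(OC)c1O | target

Total step count: 9. Longest linear sequence: 7 (steps 1, 2, 3, 6, 7, 8, 9).

**Steps most likely to fail**

Step 6.
- Risk: the second deprotonation may lag behind the first, because β-branched OCH2 groups lithiate slowly and a doubly lithiated species may aggregate or fall out of ether. The result would be mixtures of mono- and bis-arylated material, and the first carbanion would have time to attack the distal carbamate.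
- Fallback: the two ends are arylated one after the other, each by the single-site reaction with one deprotonation per molecule and recycling of unreacted material.
- First pass: setting out from 6, one equivalent of s-BuLi/(−)-sparteine, then 10 and MgBr2·OEt2, should give (2S,3R,4R)-4-aryl-2,3-dimethyl-4-(pinacolatoboryl)butyl N,N-diisopropylcarbamate F1. Alkaline peroxide converts it into the (2S,3S,4R)-hydroxy carbamate F2, and TBSCl/imidazole gives its tert-butyldimethylsilyl ether F3.
- Second pass: carbamate-directed lithiation–borylation at the remaining OCH2 group should outrun metallation of the arene by the proximity effect and give the silyloxy boronate F4. Peroxide gives the mono-silylated diol F5, and TBAF brings the sequence back to the route at 14.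

Step 8.
- Risk: the electron-rich benzylic sulfonate may ionise, be intercepted by chloride, or lose a proton to a styrene. Both hydroxyls may be sulfonylated. Amine hydrochloride may reopen the product at C5, so that it drifts towards the all-trans isomer.
- Fallback: the sulfonate is replaced by a redox dehydration of the Mitsunobu type (PPh3, DIAD, toluene, 0 °C), starting from 14 and returning at 16. The diol is taken up as an oxyphosphonium or cyclic dioxaphosphorane species. This collapses by intramolecular SN2 with inversion at one carbon in a neutral, halide-free medium, and no further isolable compound is made.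

Step 1.
- Risk: the coupling of two hindered enolates by single-electron oxidation may stall, compete with α-chlorination, or show imperfect facial selectivity and deliver meso material.
- Fallback: the C3–C4 bond is made by stereospecific alkylation instead of oxidation.
- Electrophile: commercial ethyl (S)-lactate is converted (Tf2O, 2,6-lutidine, CH2Cl2, −78 °C) into ethyl (2S)-2-{[(trifluoromethyl)sulfonyl]oxy}propanoate F6.
- Alkylation: the enolate 2, made from 1 as before, displaces the triflate with inversion on its auxiliary-controlled face. This gives ethyl (2S,3S)-4-[(4R)-4-benzyl-2-oxo-1,3-oxazolidin-3-yl]-2,3-dimethyl-4-oxobutanoate F7.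
- Return: LiBH4 then reduces both acyl groups, and the sequence, which set out from 1, rejoins the route at 4.

**Further compounds**
F1 | step 6 | (2S,3R,4R)-4-[4-(benzyloxy)-3,5-dimethoxyphenyl]-2,3-dimethyl-4-(4,4,5,5-tetramethyl-1,3,2-dioxaborolan-2-yl)butyl N,N-diisopropylcarbamate | CC1(C)OB(OC1(C)C)[C@@H](c1cc(OC)c(OCc2ccccc2)c(OC)c1)[C@@H](C)[C@H](C)COC(=O)N(C(C)C)C(C)C
F2 | step 6 | (2S,3S,4R)-4-[4-(benzyloxy)-3,5-dimethoxyphenyl]-4-hydroxy-2,3-dimethylbutyl N,N-diisopropylcarbamate | O[C@@H](c1cc(OC)c(OCc2ccccc2)c(OC)c1)[C@@H](C)[C@H](C)COC(=O)N(C(C)C)C(C)C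
F3 | step 6 | (2S,3S,4R)-4-[4-(benzyloxy)-3,5-dimethoxyphenyl]-4-[(tert-butyldimethylsilyl)oxy]-2,3-dimethylbutyl N,N-diisopropylcarbamate | CC(C)(C)[Si](C)(C)O[C@@H](c1cc(OC)c(OCc2ccccc2)c(OC)c1)[C@@H](C)[C@H](C)COC(=O)N(C(C)C)C(C)C
F4 | step 6 | tert-butyl{[(1R,2S,3R,4R)-1,4-bis[4-(benzyloxy)-3,5-dimethoxyphenyl]-2,3-dimethyl-4-(4,4,5,5-tetramethyl-1,3,2-dioxaborolan-2-yl)butyl]oxy}dimethylsilane | CC(C)(C)[Si](C)(C)O[C@@H](c1cc(OC)c(OCc2ccccc2)c(OC)c1)[C@@H](C)[C@H](C)[C@@H](B1OC(C)(C)C(C)(C)O1)c1cc(OC)c(OCc2ccccc2)c(OC)c1
F5 | step 6 | (1R,2S,3S,4R)-1,4-bis[4-(benzyloxy)-3,5-dimethoxyphenyl]-4-[(tert-butyldimethylsilyl)oxy]-2,3-dimethylbutan-1-ol | CC(C)(C)[Si](C)(C)O[C@@H](c1cc(OC)c(OCc2ccccc2)c(OC)c1)[C@@H](C)[C@H](C)[C@@H](O)c1cc(OC)c(OCc2ccccc2)c(OC)c1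
F0 | step 8 | none | none
F6 | step 1 | ethyl (2S)-2-{[(trifluoromethyl)sulfonyl]oxy}propanoate | C[C@H](OS(=O)(=O)C(F)(F)F)C(=O)OCC
F7 | step 1 | ethyl (2S,3S)-4-[(4R)-4-benzyl-2-oxo-1,3-oxazolidin-3-yl]-2,3-dimethyl-4-oxobutanoate | CCOC(=O)[C@@H](C)[C@H](C)C(=O)N1[C@H](Cc2ccccc2)COC1=O
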